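Readings and results are simulated for substances that don't exist, and the scatter is random.

You asked for a quick number, and a comparison gets you there: your run time of 30 min is shorter than the make time, 44.9 min. The make time is the time constant at which starting material goes over to open intermediate with reagent held as charged (a pseudo-first-order view). It is read from the ash run's 8.9% of open intermediate at 4.00 min, a reading with a scatter of 0.5 percentage points.

| flask | starting material | partner | reagent | remark | time |
|---|---|---|---|---|---|
| ash | 0.24 M | 0.48 M | 0.288 M | run made earlier |  |
| cedar | 0.24 M | 0.24 M | 0.288 M | run made earlier |  |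
| elm | 0.24 M | 0.36 M | 0.288 M | run made earlier |  |
| Thursday's | 0.24 M (fed, over 30.0 min) | 0.480 M | 0.288 M | a stirred flask in which starting material is dosed at a steady rate over 30.0 min without added volume, worked up at 30 min | 30 min |
| Sunday's | 0.24 M | 0.480 M | 0.288 M | a closed flask charged with all of it at once and left for 30 min | 30 min |
| Wednesday's | 0.24 M | 0.480 M | 0.288 M (fed, over 30.0 min) | all but reagent at the start; reagent goes in evenly over 30.0 min, the run ends at 30 min | 30 min |
| Saturday's | 0.24 M | 0.480 M | 0.288 M | one stirred flow tank at steady state, fed with the mixture as stated, mean residence time 30 min |  |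

| run | time / min | open intermediate / % | target / % |
|---|---|---|---|
| ash | 1.33 | 4.1 | 0.2 |
| ash | 2.50 | 6.1 | 0 |
| ash | 4.00 | 8.9 | 0 |
| ash | 6.00 | 11.1 | 1.1 |
| ash | 10.0 | 16.0 | 2.5 |
| ash | 20.0 | 21.4 | 7.7 |
| cedar | 5.00 | 10.6 | 1.5 |
| cedar | 10.0 | 18.1 | 1.1 |
| cedar | 15.0 | 22.8 | 3.7 |
| cedar | 20.0 | 28.3 | 6.0 |
| cedar | 25.0 | 29.5 | 6.4 |
| cedar | 30.0 | 32.5 | 8.7 |
| elm | 5.00 | 10.5 | 0.7 |
| elm | 10.0 | 17.3 | 2.1 |
| elm | 15.0 | 21.7 | 4.2 |
| elm | 20.0 | 24.6 | 6.7 |
| elm | 25.0 | 26.1 | 8.4 |
| elm | 30.0 | 27.3 | 9.9 |

(scatter of a reading: 0.5 percentage points)

- the stated concentrations are those of everything mixed, before any reaction; amounts are the same in each set-up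
- the feed brings no volume worth counting
- the earlier runs were made in a closed, stirred flask

- the set-up with the highest amount of open intermediate at the outlet or at the end, in percent of the starting material put in ("none" if the first two lie within 2 percentage points) (Thursday's / Sunday's / Wednesday's / Saturday's / none)
- amount of open intermediate at the outlet or at the end, in percent of the starting material put in, Thursday's
- amount of open intermediate at the outlet or at the end, in percent of the starting material put in, Sunday's
- amount of open intermediate at the outlet or at the end, in percent of the starting material put in, Wednesday's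
- amount of open intermediate at the outlet or at the end, in percent of the starting material put in, Saturday's

My own reckoning, in fractions of the charge, starts with reagent held, so Sunday's converts 48.7%. But I assume each part of starting material takes one of reagent, whose charge is 1.20 times the starting material's. Put that back: I estimate Sunday's mean reagent at 79.7% of charge, and my conversion drops to 41.3%. Saturday's tank first gives 40.0%, which leaves 66.6% of the reagent, and going round once more gives 30.8%. In Thursday's the fed starting material has on average half the contact time, and in Wednesday's the fed reagent averages half its charge, so I take about 28.4% for each. In this reckoning Sunday's leads in conversion by 10 points, against a margin of 2 points.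

These are conversions, not open intermediate. Your forecast gives open intermediate: 17.5% Thursday's, 21.3% Sunday's, 17.5% Wednesday's, 15% Saturday's, and “Batch wins by more than 2 points.”

The flasks give 13.9% Thursday's, 24.4% Sunday's, 18.9% Wednesday's and 18.3% Saturday's, so Sunday's is highest.

    open intermediate + second intermediate → target (k = 1.40 M⁻¹ min⁻¹)
    2 second intermediate → homo product (k = 0.0490 M⁻¹ min⁻¹)
    second intermediate → side product (k = 0.110 min⁻¹)
    starting material + reagent → open intermediate (k = 0.0890 M⁻¹ min⁻¹)
    reagent + partner → second intermediate (k = 0.0460 M⁻¹ min⁻¹)
    second intermediate → decomposed reagent (k = 0.0110 min⁻¹)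

Sunday's has not come to rest at 30 min, which is 0.668 make times: 63.3% of the starting material and 34% of the reagent remain. At 300 min, ten times as long, Sunday's open intermediate reads 29.5% and its target 24.4%. Sunday's reagent is then down to 0.0354%, while its starting material stands at 46.1%, far above the 0.125% that held reagent gives. For the same flask as Sunday's but with 1.2 M of reagent, taking the rate as proportional to reagent, the make time becomes 10.8 min. Two rounds then leave 8.04% of the starting material, and at its end that flask holds 11%.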